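The route rests on disconnecting, in the six-membered ring, the bond between the carbon that carries the exocyclic =CH2 and the neighbouring CH–O carbon (the one esterified by the 3-methylpent-2-enoate). A nickel-catalysed reductive alkyne–aldehyde cyclisation closes this last ring of the trans-hydrindane and creates the methylidene group and the allylic carbinol in one operation. Its precursor is a fully substituted, monocyclic cyclopentanone that carries an ethynyl group and a 2-methyl-5-oxopentan-3-yl chain on adjacent, trans-disposed carbons. It is assembled by two successive conjugate additions to a chiral cyclopentenone, and the two ring acyloxy stereocentres are completed by invertive Mitsunobu esterification.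

Key step: step 11

Remark: the sulfur stereocentre of the allylic sulfoxide (6, 8–12, 14–16) is left undefined in the SMILES; it plays no role after step 3 and is removed in step 9.

Step 1
Reactants: 1 (S)-4-[(tert-butyldimethylsilyl)oxy]cyclopent-2-en-1-one
Product: 3 (S)-4-[(trimethylsilyl)ethynyl]cyclopent-2-en-1-one, via silyloxy ketone 2 (not isolated)
Conditions: Me2AlC≡CSiMe3 (from LiC≡CSiMe3 + Me2AlCl), Ni(acac)2 (5 mol%), DIBAL-H (5 mol%), Et2O, −5 °C; aq. NH4Cl; then DBU, CH2Cl2, −20 → 0 °C
Reagents that add atoms: dimethyl[(trimethylsilyl)ethynyl]aluminium, C[Al](C)C#C[Si](C)(C)C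
Why: Nickel-catalysed conjugate alkynylation of the s-trans enone should occur anti to the silyloxy group, and E1cB loss of the silanol (addition–elimination) transposes the enone, so the C4 stereocentre derives from the starting enone.

Step 2
Reactants: 4 4-methylpent-1-en-3-ol (racemic)
Product: 6 (E)-(4-methylpent-2-en-1-yl) phenyl sulfoxide, via sulfenate ester 5 (not isolated)
Conditions: PhSCl, Et3N, Et2O, −78 °C → rt
Reagents that add atoms: benzenesulfenyl chloride, ClSc1ccccc1
Why: O-Sulfenylation followed by Mislow–Evans [2,3]-sigmatropic rearrangement of the allylic sulfenate, with the isopropyl group pseudo-equatorial in the envelope transition state, should give the (E)-allylic sulfoxide.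

Step 3
Reactants: 3 (S)-4-[(trimethylsilyl)ethynyl]cyclopent-2-en-1-one; 6 (E)-(4-methylpent-2-en-1-yl) phenyl sulfoxide; 7 acetaldehyde
Product: 10 (2R,3R,4S)-2-[(1S)-1-hydroxyethyl]-3-[(1E,3R)-4-methyl-1-(phenylsulfinyl)pent-1-en-3-yl]-4-[(trimethylsilyl)ethynyl]cyclopentan-1-one, via lithiated sulfoxide 8 (not isolated), via lithium enolate 9 (not isolated)
Conditions: 6 (2.2 equiv), LDA (2.2 equiv), THF, −78 °C; 3, −78 °C, 15 min; Cp2ZrCl2, −78 → −40 °C; MeCHO (excess), −78 °C; aq. NH4Cl
Reagents that add atoms: none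
Why: Michael addition of the lithiated (E)-allylic sulfoxide through its γ-carbon, via a lithium-bridged ten-membered chair–chair transition state, should set C3 (anti to the C4 alkynyl group) and the isopropyl-bearing carbon (from the E geometry) with kinetic selection of the matched sulfoxide enantiomer, and the regiodefined enolate, transmetalated to zirconium, should undergo a syn-selective aldol addition to acetaldehyde anti to the new C3 substituent, setting C2 and the carbinol carbon.

Step 4
Reactants: 10 (2R,3R,4S)-2-[(1S)-1-hydroxyethyl]-3-[(1E,3R)-4-methyl-1-(phenylsulfinyl)pent-1-en-3-yl]-4-[(trimethylsilyl)ethynyl]cyclopentan-1-one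
Product: 11 triethylsilyl ether of 10
Conditions: Et3SiCl, imidazole, DMF, 0 °C → rt
Reagents that add atoms: chlorotriethylsilane, CC[Si](Cl)(CC)CC
Why: Silyl ether protection of the secondary carbinol so that it survives enolate formation in step 5 without β-elimination or retro-aldol cleavage; no stereocentre is touched.

Step 5
Reactants: 11 triethylsilyl ether of 10
Product: 12 (2R,3R,4S,5S)-5-hydroxy-3-[(1E,3R)-4-methyl-1-(phenylsulfinyl)pent-1-en-3-yl]-2-[(1S)-1-(triethylsilyloxy)ethyl]-4-[(trimethylsilyl)ethynyl]cyclopentan-1-one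
Conditions: KHMDS (1.05 equiv), THF, −78 °C; then 2-(phenylsulfonyl)-3-phenyloxaziridine, −78 °C; aq. NH4Cl
Reagents that add atoms: 2-(phenylsulfonyl)-3-phenyloxaziridine, O=S(=O)(c1ccccc1)N1OC1c1ccccc1
Why: Kinetic deprotonation at the unhindered C5 methylene and Davis oxidation of the enolate anti to the adjacent C4 alkynyl group should give the trans α-hydroxy ketone, the C5 epimer that the inversion of step 6 requires.

Step 6
Reactants: 12 (2R,3R,4S,5S)-5-hydroxy ketone; 13 (R)-2-methylbutanoic acid
Product: 14 (2R,3R,4S,5R)-5-{[(2R)-2-methylbutanoyl]oxy}-3-[(1E,3R)-4-methyl-1-(phenylsulfinyl)pent-1-en-3-yl]-2-[(1S)-1-(triethylsilyloxy)ethyl]-4-[(trimethylsilyl)ethynyl]cyclopentan-1-one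
Conditions: PPh3, DIAD, THF, 0 °C → rt
Reagents that add atoms: none
Why: Mitsunobu esterification, an SN2 displacement of the oxyphosphonium group at the carbon α to the ketone, should invert C5 and place the ester cis to the slim alkynyl group; the stereocentre of the acid is not involved.

Step 7
Reactants: 14 (2R,3R,4S,5R)-silyl-protected ester
Product: 15 (2R,3R,4S,5R)-4-ethynyl-2-[(1S)-1-hydroxyethyl]-5-{[(2R)-2-methylbutanoyl]oxy}-3-[(1E,3R)-4-methyl-1-(phenylsulfinyl)pent-1-en-3-yl]cyclopentan-1-one
Conditions: TBAF, AcOH (1:1), THF, 0 °C → rt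
Reagents that add atoms: none
Why: Fluoride-mediated desilylation should cleave both the O–SiEt3 ether and the C(sp)–SiMe3 bond, the acetic acid buffer keeping the medium non-basic for the α-acyloxy ketone and the β-hydroxy ketone.

Step 8
Reactants: 15 (2R,3R,4S,5R)-4-ethynyl hydroxy ketone
Product: 16 (2R,3R,4S,5R)-2-[(1S)-1-acetoxyethyl]-4-ethynyl-5-{[(2R)-2-methylbutanoyl]oxy}-3-[(1E,3R)-4-methyl-1-(phenylsulfinyl)pent-1-en-3-yl]cyclopentan-1-one
Conditions: Ac2O, pyridine, DMAP (cat.), CH2Cl2, 0 °C
Reagents that add atoms: acetic anhydride, CC(=O)OC(C)=O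
Why: Nucleophile-catalysed acetylation of the only free hydroxyl group; the weak base and low temperature should avoid E1cB loss of acetate.

Step 9
Reactants: 16 acetoxy vinyl sulfoxide
Product: 17 (2R,3R,4S,5R)-2-[(1S)-1-acetoxyethyl]-4-ethynyl-5-{[(2R)-2-methylbutanoyl]oxy}-3-[(1E,3R)-4-methyl-1-(phenylsulfanyl)pent-1-en-3-yl]cyclopentan-1-one
Conditions: NaI, (CF3CO)2O, acetone, −40 °C; aq. Na2S2O3
Reagents that add atoms: none
Why: Sulfoxide deoxygenation (O-acylation by the anhydride, then reduction of the acyloxysulfonium ion by iodide) should give the vinyl sulfide, a masked aldehyde, without touching the esters, the ketone or the alkyne.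

Step 10
Reactants: 17 vinyl sulfide
Product: 18 (2R,3R,4S,5R)-2-[(1S)-1-acetoxyethyl]-4-ethynyl-5-{[(2R)-2-methylbutanoyl]oxy}-3-[(3R)-2-methyl-5-oxopentan-3-yl]cyclopentan-1-one
Conditions: TiCl4, H2O, MeCN, 0 °C
Reagents that add atoms: water, O
Why: Lewis acid-promoted hydrolysis of the vinyl sulfide (β-protonation to the thionium ion, addition of water, loss of thiophenol) should unmask the aldehyde; the isopropyl-bearing stereocentre is β to the new carbonyl and cannot epimerise.

Step 11
Reactants: 18 acetylenic aldehyde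
Product: 20 (1R,3R,3aR,4R,6R,7aS)-3-[(1S)-1-acetoxyethyl]-6-hydroxy-7-methylidene-2-oxo-4-(propan-2-yl)octahydro-1H-inden-1-yl (2R)-2-methylbutanoate, via triethylsilyl ether 19 (not isolated)
Conditions: Ni(cod)2 (20 mol%), PBu3 (40 mol%), Et3SiH (5 equiv), THF, rt, slow addition of 18; then HF·pyridine, THF/pyridine, 0 °C
Reagents that add atoms: none
Why: Ni(0) binds the terminal alkyne and the aldehyde and undergoes oxidative cyclisation to an oxanickelacyclopentene, forming the bond between the internal alkyne carbon and the aldehyde carbon; σ-bond metathesis of the Ni–O bond with Et3SiH and C–H reductive elimination release the methylidene group and the silyl ether, which HF·pyridine cleaves. The closest known reaction type is the nickel-catalysed reductive cyclisation of ynals with silanes. The six-membered ring closes in the 6-exo-dig mode, and because the two ring-fusion carbons are already trans on the cyclopentanone a trans-hydrindane results. The only new stereocentre, the carbinol carbon, is under substrate control: the forming ring is a chair with the ring-fusion bonds and the isopropyl group equatorial, and the planar five-membered nickelacycle forces the C–O bond into the plane of the developing exocyclic alkene, that is equatorial. The step needs chemoselectivity for the aldehyde over the ketone and esters and regioselectivity for the internal alkyne carbon, secured by the higher reactivity of the aldehyde, by the six- versus seven-membered ring and by slow addition at high dilution, which suppresses alkyne oligomerisation. The equatorial alcohol is the epimer that the invertive esterification of step 12 requires.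

Step 12
Reactants: 20 equatorial allylic alcohol; 21 (E)-3-methylpent-2-enoic acid
Product: 22 (1R,3R,3aR,4R,6S,7aS)-3-[(1S)-1-acetoxyethyl]-7-methylidene-1-{[(2R)-2-methylbutanoyl]oxy}-2-oxo-4-(propan-2-yl)octahydro-1H-inden-6-yl (2E)-3-methylpent-2-enoate
Conditions: PPh3, DIAD, toluene, 0 °C → rt
Reagents that add atoms: none
Why: Mitsunobu esterification, with SN2 attack of the carboxylate along the axial trajectory on the oxyphosphonium salt of the equatorial allylic alcohol, should invert the carbinol carbon to the axial ester of the target under neutral conditions that spare the β-acetoxy ketone and the α-acyloxy ketone; the (E)-alkene of the acid is not touched.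

Compound list
1 | (S)-4-[(tert-butyldimethylsilyl)oxy]cyclopent-2-en-1-one | O=C1C=C[C@@H](O[Si](C)(C)C(C)(C)C)C1 | starting material
2 | (3R,4S)-4-[(tert-butyldimethylsilyl)oxy]-3-[(trimethylsilyl)ethynyl]cyclopentan-1-one (trans) | C[Si](C)(C)C#C[C@@H]1[C@@H](O[Si](C)(C)C(C)(C)C)CC(=O)C1 | intermediate
3 | (S)-4-[(trimethylsilyl)ethynyl]cyclopent-2-en-1-one | C[Si](C)(C)C#C[C@@H]1C=CC(=O)C1 | intermediate
4 | 4-methylpent-1-en-3-ol (racemic) | CC(C)C(O)C=C | starting material
5 | 4-methylpent-1-en-3-yl benzenesulfenate (racemic) | CC(C)C(OSc1ccccc1)C=C | intermediate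
6 | (E)-(4-methylpent-2-en-1-yl) phenyl sulfoxide (racemic at sulfur) | CC(C)/C=C/CS(=O)c1ccccc1 | intermediate
7 | acetaldehyde | CC=O | starting material
8 | α-lithio derivative of 6 | CC(C)/C=C/C([Li])S(=O)c1ccccc1 | intermediate
9 | lithium (3R,4S)-3-[(1E,3R)-4-methyl-1-(phenylsulfinyl)pent-1-en-3-yl]-4-[(trimethylsilyl)ethynyl]cyclopent-1-en-1-olate | C[Si](C)(C)C#C[C@@H]1[C@H](C=C(O[Li])C1)[C@@H](C(C)C)/C=C/S(=O)c1ccccc1 | intermediate
10 | (2R,3R,4S)-2-[(1S)-1-hydroxyethyl]-3-[(1E,3R)-4-methyl-1-(phenylsulfinyl)pent-1-en-3-yl]-4-[(trimethylsilyl)ethynyl]cyclopentan-1-one (all-trans ring) | C[Si](C)(C)C#C[C@@H]1[C@H]([C@H]([C@H](C)O)C(=O)C1)[C@@H](C(C)C)/C=C/S(=O)c1ccccc1 | intermediate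
11 | triethylsilyl ether of 10 | C[Si](C)(C)C#C[C@@H]1[C@H]([C@H]([C@H](C)O[Si](CC)(CC)CC)C(=O)C1)[C@@H](C(C)C)/C=C/S(=O)c1ccccc1 | intermediate
12 | (2R,3R,4S,5S)-5-hydroxy derivative of 11 (OH trans to the alkynyl group) | C[Si](C)(C)C#C[C@@H]1[C@H]([C@H]([C@H](C)O[Si](CC)(CC)CC)C(=O)[C@H]1O)[C@@H](C(C)C)/C=C/S(=O)c1ccccc1 | intermediate
13 | (R)-2-methylbutanoic acid | CC[C@@H](C)C(=O)O | starting material
14 | (2R,3R,4S,5R)-5-{[(2R)-2-methylbutanoyl]oxy} ester (ester cis to the alkynyl group), silyl groups retained | C[Si](C)(C)C#C[C@@H]1[C@H]([C@H]([C@H](C)O[Si](CC)(CC)CC)C(=O)[C@@H]1OC(=O)[C@H](C)CC)[C@@H](C(C)C)/C=C/S(=O)c1ccccc1 | intermediate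
15 | (2R,3R,4S,5R)-4-ethynyl-2-[(1S)-1-hydroxyethyl]-5-{[(2R)-2-methylbutanoyl]oxy}-3-[(1E,3R)-4-methyl-1-(phenylsulfinyl)pent-1-en-3-yl]cyclopentan-1-one | C#C[C@@H]1[C@H]([C@H]([C@H](C)O)C(=O)[C@@H]1OC(=O)[C@H](C)CC)[C@@H](C(C)C)/C=C/S(=O)c1ccccc1 | intermediate
16 | (1S)-acetate of 15 | C#C[C@@H]1[C@H]([C@H]([C@H](C)OC(C)=O)C(=O)[C@@H]1OC(=O)[C@H](C)CC)[C@@H](C(C)C)/C=C/S(=O)c1ccccc1 | intermediate
17 | (E)-vinyl phenyl sulfide corresponding to 16 | C#C[C@@H]1[C@H]([C@H]([C@H](C)OC(C)=O)C(=O)[C@@H]1OC(=O)[C@H](C)CC)[C@@H](C(C)C)/C=C/Sc1ccccc1 | intermediate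
18 | (2R,3R,4S,5R)-2-[(1S)-1-acetoxyethyl]-4-ethynyl-5-{[(2R)-2-methylbutanoyl]oxy}-3-[(3R)-2-methyl-5-oxopentan-3-yl]cyclopentan-1-one | C#C[C@@H]1[C@H]([C@H]([C@H](C)OC(C)=O)C(=O)[C@@H]1OC(=O)[C@H](C)CC)[C@@H](C(C)C)CC=O | intermediate
19 | triethylsilyl ether of 20 | C=C1[C@@H]2[C@H]([C@H]([C@H](C)OC(C)=O)C(=O)[C@@H]2OC(=O)[C@H](C)CC)[C@@H](C(C)C)C[C@H]1O[Si](CC)(CC)CC | intermediate
20 | (1R,3R,3aR,4R,6R,7aS)-3-[(1S)-1-acetoxyethyl]-6-hydroxy-7-methylidene-2-oxo-4-(propan-2-yl)octahydro-1H-inden-1-yl (2R)-2-methylbutanoate (trans-fused, equatorial OH) | C=C1[C@@H]2[C@H]([C@H]([C@H](C)OC(C)=O)C(=O)[C@@H]2OC(=O)[C@H](C)CC)[C@@H](C(C)C)C[C@H]1O | intermediate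
21 | (E)-3-methylpent-2-enoic acid | CC/C(C)=C/C(=O)O | starting material
22 | (1R,3R,3aR,4R,6S,7aS)-3-[(1S)-1-acetoxyethyl]-7-methylidene-1-{[(2R)-2-methylbutanoyl]oxy}-2-oxo-4-(propan-2-yl)octahydro-1H-inden-6-yl (2E)-3-methylpent-2-enoate (CNP0289166.2) | C=C1[C@@H]2[C@H]([C@H]([C@H](C)OC(C)=O)C(=O)[C@@H]2OC(=O)[C@H](C)CC)[C@@H](C(C)C)C[C@@H]1OC(=O)/C=C(\C)CC | target

Total step count: 12. Longest linear sequence: 11 steps (step 1, then steps 3–12).

Steps most likely to fail

Step 11. Oligomerisation or hydrosilylation of the terminal alkyne may outrun the oxidative cyclisation, and Ni(0) may reductively cleave the C–O bond α to the ketone. The fallback sets out from vinyl sulfide 17 and closes the same bond by a chromium-mediated carbonyl addition. Iodoboration of the terminal alkyne with B-iodo-9-BBN and protonolysis with AcOH should give the 2-iodoalkene F3. Hydrolysis with TiCl4/H2O as in step 10 should give the iodo aldehyde F4. An intramolecular Nozaki–Hiyama–Kishi reaction (CrCl2, cat. NiCl2, DMF) should then return to alcohol 20. Should its carbinol epimer predominate, that compound is the axial alcohol F6 of the last fallback and is acylated directly.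

Step 3. Discrimination between the two sulfoxide enantiomers may be incomplete, the basic carbanion may deprotonate the γ-position of enone 3, and the syn-selectivity of the zirconium aldol may erode. The fallback sets out from 3 and 6 and separates the two bond formations. Enolate 9 is intercepted with Me3SiCl to give the silyl enol ether F1, which is freed from the excess sulfoxide. A fluoride-catalysed (TASF) aldol addition to 7 through an open transition state should give the syn aldol trimethylsilyl ether F2, and mild acid (citric acid, MeOH) returns to 10.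

Step 12. The carboxylate may attack the methylene terminus (SN2′), or the activated alcohol may eliminate instead of undergoing direct displacement. The fallback sets out from 20 and splits inversion and acylation. Mitsunobu reaction with the more acidic chloroacetic acid should give the inverted chloroacetate F5. Thiourea (NaHCO3, EtOH) should remove the chloroacetyl group selectively to give the axial alcohol F6. Steglich esterification with 21 (DIC, cat. DMAP, CH2Cl2, 0 °C) then proceeds with retention and returns to 22.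

Further compounds
F1 | step 3 | trimethylsilyl enol ether of the conjugate adduct (from enolate 9) | C[Si](C)(C)C#C[C@@H]1[C@H](C=C(O[Si](C)(C)C)C1)[C@@H](C(C)C)/C=C/S(=O)c1ccccc1
F2 | step 3 | trimethylsilyl ether of 10 | C[Si](C)(C)C#C[C@@H]1[C@H]([C@H]([C@H](C)O[Si](C)(C)C)C(=O)C1)[C@@H](C(C)C)/C=C/S(=O)c1ccccc1
F3 | step 11 | 4-(1-iodoethenyl) analogue of vinyl sulfide 17 | C=C(I)[C@@H]1[C@H]([C@H]([C@H](C)OC(C)=O)C(=O)[C@@H]1OC(=O)[C@H](C)CC)[C@@H](C(C)C)/C=C/Sc1ccccc1
F4 | step 11 | 4-(1-iodoethenyl) analogue of aldehyde 18 | C=C(I)[C@@H]1[C@H]([C@H]([C@H](C)OC(C)=O)C(=O)[C@@H]1OC(=O)[C@H](C)CC)[C@@H](C(C)C)CC=O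
F5 | step 12 | (6S)-chloroacetate (axial, inverted) of 20 | C=C1[C@@H]2[C@H]([C@H]([C@H](C)OC(C)=O)C(=O)[C@@H]2OC(=O)[C@H](C)CC)[C@@H](C(C)C)C[C@@H]1OC(=O)CCl
F6 | step 12 | (6S)-alcohol (axial epimer of 20) | C=C1[C@@H]2[C@H]([C@H]([C@H](C)OC(C)=O)C(=O)[C@@H]2OC(=O)[C@H](C)CC)[C@@H](C(C)C)C[C@@H]1O
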